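**Plan**

1. Numbering: ring A = C1(OAc)–C2H2–C3H–C8H–C9H=C10(CH3); ring B = C3–C4(CH3)–C5(OAc)–C6H2–C7(=C11)–C8; C11 bears CH3 and C12H2OCHO. Cuts: the three ester C–O bonds, C1–H (back to the enone), C10–CH3, then both bonds of C10 (C1–C10, C9–C10), which contracts ring A to the five-membered ring C1–C2–C3–C8–C9.
2. Further cuts: C3–C8, C1–C9 and C1–C2 (Pauson–Khand), C7–C8 (Sonogashira), C7–C11 (aldol) and C4–C5 (crotylboration), down to four commercial pieces.
3. Enabling feature: the triad C1(O)–C10(CH3)=C9(H) of ring A is, at the ketone level, a 2-substituted cyclohex-2-enone. That is exactly what the cyclopropyl-to-allyl cation opening of a dibromocarbene adduct of a C1=C9 enol ether of the five-membered ring delivers, with C10 as the inserted carbon.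
4. Forward: the acyclic chain is assembled first; ring B and a cyclopentenone then form together from the 1,7-enyne; the five-membered ring is expanded by one carbon to ring A; methylation, reduction and acylation finish the route.
5. Stereochemistry: C4/C5 from catalyst-controlled syn-crotylboration; C3 from the chair-like enyne cyclisation (trans to the C4 methyl); C8 from conjugate hydride delivery (cis fusion, also the thermodynamic one); C1 from hydride attack on the convex face; the C7=C11 geometry from an (E)-enol tosylate coupled with retention.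

Key step: step 12

Remark: the (S)-phosphoric acid is assumed to deliver the crotyl group to the Si face of aldehyde 1 (closed chair model); were the opposite sense found, the (R)-catalyst would be used without other change.

**Route**

Step 1
Reactants: 1 3-[(tert-butyldimethylsilyl)oxy]propanal; 2 (Z)-crotylboronic acid pinacol ester
Product: 4 (3R,4R)-1-[(tert-butyldimethylsilyl)oxy]-4-methylhex-5-en-3-ol, via pinacol borate ester 3 (not isolated)
Conditions: (S)-TRIP [(S)-3,3′-bis(2,4,6-triisopropylphenyl)-1,1′-binaphthyl-2,2′-diyl hydrogen phosphate, 5 mol %], toluene, −30 °C; aqueous NaHCO3 work-up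
Reagents that add atoms: none
Why: Chiral phosphoric acid-catalysed crotylboration through a closed chair transition state, in which the (Z)-boronate gives the syn relationship and Si-face delivery sets the carbinol as R, so that C5 and C4 of the target are both fixed here.

Step 2
Reactants: 4 (3R,4R)-1-[(tert-butyldimethylsilyl)oxy]-4-methylhex-5-en-3-ol
Product: 5 (3R,4R)-1-[(tert-butyldimethylsilyl)oxy]-4-methylhex-5-en-3-yl pivalate
Conditions: PivCl, pyridine, DMAP (cat.), CH2Cl2, 0 → 23 °C
Reagents that add atoms: pivaloyl chloride CC(C)(C)C(Cl)=O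
Why: DMAP-catalysed acylation of the secondary alcohol, the pivalate being chosen because it should survive the later basic steps and fall off in the final hydride reduction.

Step 3
Reactants: 5 (3R,4R)-1-[(tert-butyldimethylsilyl)oxy]-4-methylhex-5-en-3-yl pivalate
Product: 6 (3R,4R)-1-hydroxy-4-methylhex-5-en-3-yl pivalate
Conditions: HF·pyridine, THF–pyridine, 0 → 23 °C
Reagents that add atoms: none
Why: Fluoride-mediated cleavage of the primary silyl ether, which should leave the hindered ester untouched and not induce acyl migration.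

Step 4
Reactants: 6 (3R,4R)-1-hydroxy-4-methylhex-5-en-3-yl pivalate
Product: 7 (3R,4R)-4-methyl-1-oxohex-5-en-3-yl pivalate
Conditions: Dess–Martin periodinane, NaHCO3, CH2Cl2, 0 → 23 °C
Reagents that add atoms: none
Why: Dess–Martin oxidation of a primary alcohol to the aldehyde, buffered so that the β-acyloxy aldehyde does not eliminate.

Step 5
Reactants: 7 (3R,4R)-4-methyl-1-oxohex-5-en-3-yl pivalate; 8 methyl propanoate
Product: 9 methyl (5R,6R)-3-hydroxy-2,6-dimethyl-5-(pivaloyloxy)oct-7-enoate (mixture at C2 and C3)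
Conditions: LiN(i-Pr)2, THF, −78 °C; then 7
Reagents that add atoms: none
Why: Aldol addition of the ester lithium enolate to the aldehyde at low temperature, the two new stereocentres being of no consequence because both are erased in steps 6 and 7.

Step 6
Reactants: 9 methyl (5R,6R)-3-hydroxy-2,6-dimethyl-5-(pivaloyloxy)oct-7-enoate
Product: 10 methyl (5R,6R)-2,6-dimethyl-3-oxo-5-(pivaloyloxy)oct-7-enoate
Conditions: Dess–Martin periodinane, CH2Cl2, 23 °C
Reagents that add atoms: none
Why: Dess–Martin oxidation of a β-hydroxy ester to the α-methyl β-keto ester under neutral conditions.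

Step 7
Reactants: 10 methyl (5R,6R)-2,6-dimethyl-3-oxo-5-(pivaloyloxy)oct-7-enoate
Product: 11 methyl (2E,5R,6R)-2,6-dimethyl-5-(pivaloyloxy)-3-(tosyloxy)octa-2,7-dienoate
Conditions: TsCl, Me2N(CH2)6NMe2, MeCN, 0 °C
Reagents that add atoms: p-toluenesulfonyl chloride Cc1ccc(cc1)S(Cl)(=O)=O
Why: Stereoselective enol tosylation of an α-substituted β-keto ester under non-chelating amine conditions, where the enolate with oxide and ester anti is trapped to give the (E)-isomer (OTs trans to CO2Me, cis to the α-methyl), which encodes the C7=C11 geometry of the target.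

Step 8
Reactants: 11 methyl (2E,5R,6R)-2,6-dimethyl-5-(pivaloyloxy)-3-(tosyloxy)octa-2,7-dienoate; 12 ethynyltrimethylsilane
Product: 13 methyl (2E,5R,6R)-2,6-dimethyl-5-(pivaloyloxy)-3-[(trimethylsilyl)ethynyl]octa-2,7-dienoate
Conditions: PdCl2(PPh3)2 (5 mol %), CuI (10 mol %), i-Pr2NH, DMF, 50 °C
Reagents that add atoms: none
Why: Sonogashira coupling of the electron-poor β-tosyloxy acrylate, which proceeds with retention of alkene geometry so that the alkyne (later C8) ends cis to the C11 methyl.

Step 9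
Reactants: 13 methyl (2E,5R,6R)-2,6-dimethyl-5-(pivaloyloxy)-3-[(trimethylsilyl)ethynyl]octa-2,7-dienoate
Product: 14 methyl (2E,5R,6R)-3-ethynyl-2,6-dimethyl-5-(pivaloyloxy)octa-2,7-dienoate
Conditions: K2CO3 (cat.), MeOH, 0 °C
Reagents that add atoms: none
Why: Base-catalysed methanolysis of the C(sp)–Si bond, kept cold and short so that the methyl ester, the pivalate and the conjugated enyne are not attacked.

Step 10
Reactants: 14 methyl (2E,5R,6R)-3-ethynyl-2,6-dimethyl-5-(pivaloyloxy)octa-2,7-dienoate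
Product: 15 methyl (2E)-2-[(3aR,4R,5R)-4-methyl-2-oxo-5-(pivaloyloxy)-2,3,3a,4,5,6-hexahydro-7H-inden-7-ylidene]propanoate
Conditions: Co2(CO)8 (15 mol %), tetramethylthiourea (90 mol %), CO (1 atm), toluene, 70 °C
Reagents that add atoms: carbon monoxide [C-]#[O+]
Why: Intramolecular Pauson–Khand [2+2+1] reaction of the 1,7-enyne, which closes ring B (C3–C8) and the cyclopentenone together and sets C3 in a chair-like cyclisation with the C4 methyl and C5 pivalate equatorial, placing the new C3–C2 bond trans to the C4 methyl.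

Step 11
Reactants: 15 methyl (2E)-2-[(3aR,4R,5R)-4-methyl-2-oxo-5-(pivaloyloxy)-2,3,3a,4,5,6-hexahydro-7H-inden-7-ylidene]propanoate
Product: 16 methyl (2E)-2-[(3aS,4R,5R,7aS)-2-[(dimethylphenylsilyl)oxy]-4-methyl-5-(pivaloyloxy)-3,3a,4,5,6,7a-hexahydro-7H-inden-7-ylidene]propanoate
Conditions: [(Ph3P)CuH]6 (3 mol %), PhMe2SiH, toluene, 0 → 23 °C
Reagents that add atoms: dimethylphenylsilane C[SiH](C)c1ccccc1
Why: Copper hydride-catalysed 1,4-hydrosilylation of the enone, in which hydride should add to C8 on the face of the C3 hydrogen to give the cis ring fusion (the isomer free of allylic 1,3-strain with the C11 methyl) while O-silylation fixes the enol ether double bond at C1=C9 and the hindered tetrasubstituted enoate stays untouched.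

Step 12
Reactants: 16 methyl (2E)-2-[(3aS,4R,5R,7aS)-2-[(dimethylphenylsilyl)oxy]-4-methyl-5-(pivaloyloxy)-3,3a,4,5,6,7a-hexahydro-7H-inden-7-ylidene]propanoate
Product: 18 methyl (2E)-2-[(3R,4R,4aS,8aS)-7-bromo-4-methyl-6-oxo-3-(pivaloyloxy)-3,4,4a,5,6,8a-hexahydronaphthalen-1(2H)-ylidene]propanoate, via dibromocyclopropane 17 (not isolated)
Conditions: CHBr3, KOt-Bu, pentane, −30 → 23 °C
Reagents that add atoms: bromoform BrC(Br)Br
Why: Dibromocarbene adds to the electron-rich C1=C9 enol ether to give the 1-siloxy-6,6-dibromobicyclo[3.1.0]hexane 17; ionisation of the endo C–Br bond with concerted disrotatory opening of the C1–C9 bond (cyclopropyl-to-allyl cation), pushed by the siloxy oxygen, and loss of the silyl group to bromide then give the 2-bromocyclohex-2-enone. The closest known reaction type is the one-carbon ring expansion of cyclic silyl enol ethers to 2-halocycloalk-2-enones through their dihalocarbene adducts. The only ring that is closed is the transient cyclopropane, by [2+1] cheletropic addition; ring A is not closed by a cyclisation but arises when C10 is inserted between C1 and C9 of the five-membered ring through cleavage of the ring-fusion bond of 17. No new stereocentre remains, since C1 and C9 of 17 (formed on either face) become sp2 again, and C8, now γ to the ketone, already has the thermodynamically preferred cis configuration. The step needs chemoselectivity for the enol ether over the C7=C11 alkene, secured because that alkene is a hindered, electron-poor tetrasubstituted enoate facing an electrophilic carbene. It also needs regioselective insertion, secured by the enol ether position fixed in step 11, and an endo bromide for the opening, which a gem-dibromide always has.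

Step 13
Reactants: 18 methyl (2E)-2-[(3R,4R,4aS,8aS)-7-bromo-4-methyl-6-oxo-3-(pivaloyloxy)-3,4,4a,5,6,8a-hexahydronaphthalen-1(2H)-ylidene]propanoate
Product: 19 methyl (2E)-2-[(3R,4R,4aS,8aS)-4,7-dimethyl-6-oxo-3-(pivaloyloxy)-3,4,4a,5,6,8a-hexahydronaphthalen-1(2H)-ylidene]propanoate
Conditions: MeZnCl, Pd[P(t-Bu)3]2 (5 mol %), THF–NMP, 23 °C
Reagents that add atoms: methylzinc chloride C[Zn]Cl
Why: Negishi coupling of an α-bromoenone with an alkylzinc reagent, which installs the C10 methyl without touching the ketone, the esters or the C8 stereocentre.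

Step 14
Reactants: 19 methyl (2E)-2-[(3R,4R,4aS,8aS)-4,7-dimethyl-6-oxo-3-(pivaloyloxy)-3,4,4a,5,6,8a-hexahydronaphthalen-1(2H)-ylidene]propanoate
Product: 20 (2E)-2-[(3R,4R,4aS,6R,8aS)-3,6-dihydroxy-4,7-dimethyl-3,4,4a,5,6,8a-hexahydronaphthalen-1(2H)-ylidene]propan-1-ol
Conditions: i-Bu2AlH (8 equiv), CH2Cl2, −78 → 0 °C; aqueous potassium sodium tartrate
Reagents that add atoms: none
Why: Hydride reduction that turns the enone into the allylic alcohol (1,2-addition), the enoate into the primary allylic alcohol and the pivalate into the free C5 alcohol in one operation, with C1 set by attack on the convex face of the folded cis-decalenone, anti to the axial C3–C4 bond, which gives the C1 hydroxyl cis to ring B.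

Step 15
Reactants: 20 (2E)-2-[(3R,4R,4aS,6R,8aS)-3,6-dihydroxy-4,7-dimethyl-3,4,4a,5,6,8a-hexahydronaphthalen-1(2H)-ylidene]propan-1-ol
Product: 21 (2E)-2-[(3R,4R,4aS,6R,8aS)-3,6-dihydroxy-4,7-dimethyl-3,4,4a,5,6,8a-hexahydronaphthalen-1(2H)-ylidene]propyl formate
Conditions: HCO2CH2CF3 (1.5 equiv), THF, 23 °C
Reagents that add atoms: 2,2,2-trifluoroethyl formate O=COCC(F)(F)F
Why: Formyl transfer from an activated formate ester, which should be selective for the unhindered primary allylic alcohol over the two secondary alcohols (one pseudoaxial and shielded by ring B, one flanked by the C4 methyl).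

Step 16
Reactants: 21 (2E)-2-[(3R,4R,4aS,6R,8aS)-3,6-dihydroxy-4,7-dimethyl-3,4,4a,5,6,8a-hexahydronaphthalen-1(2H)-ylidene]propyl formate
Product: 22 (2E)-2-[(3R,4R,4aS,6R,8aS)-3,6-diacetoxy-4,7-dimethyl-3,4,4a,5,6,8a-hexahydronaphthalen-1(2H)-ylidene]propyl formate (CNP0262962.1)
Conditions: Ac2O, pyridine, DMAP (cat.), CH2Cl2, 0 → 23 °C
Reagents that add atoms: acetic anhydride CC(=O)OC(C)=O
Why: DMAP-catalysed acetylation of both secondary alcohols under conditions that a formate ester tolerates, with no stereocentre touched.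

**Compound list**

1 | 3-[(tert-butyldimethylsilyl)oxy]propanal | O=CCCO[Si](C)(C)C(C)(C)C | starting material
2 | (Z)-crotylboronic acid pinacol ester | C/C=C\CB1OC(C)(C)C(C)(C)O1 | starting material
3 | pinacol borate ester of 4 | C=C[C@@H](C)[C@H](OB1OC(C)(C)C(C)(C)O1)CCO[Si](C)(C)C(C)(C)C | intermediate
4 | (3R,4R)-1-[(tert-butyldimethylsilyl)oxy]-4-methylhex-5-en-3-ol | C=C[C@@H](C)[C@H](O)CCO[Si](C)(C)C(C)(C)C | intermediate
5 | (3R,4R)-1-[(tert-butyldimethylsilyl)oxy]-4-methylhex-5-en-3-yl pivalate | C=C[C@@H](C)[C@H](OC(=O)C(C)(C)C)CCO[Si](C)(C)C(C)(C)C | intermediate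
6 | (3R,4R)-1-hydroxy-4-methylhex-5-en-3-yl pivalate | C=C[C@@H](C)[C@H](OC(=O)C(C)(C)C)CCO | intermediate
7 | (3R,4R)-4-methyl-1-oxohex-5-en-3-yl pivalate | C=C[C@@H](C)[C@H](OC(=O)C(C)(C)C)CC=O | intermediate
8 | methyl propanoate | CCC(=O)OC | starting material
9 | methyl (5R,6R)-3-hydroxy-2,6-dimethyl-5-(pivaloyloxy)oct-7-enoate (mixture at C2, C3) | C=C[C@@H](C)[C@H](OC(=O)C(C)(C)C)CC(O)C(C)C(=O)OC | intermediate
10 | methyl (5R,6R)-2,6-dimethyl-3-oxo-5-(pivaloyloxy)oct-7-enoate | C=C[C@@H](C)[C@H](OC(=O)C(C)(C)C)CC(=O)C(C)C(=O)OC | intermediate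
11 | methyl (2E,5R,6R)-2,6-dimethyl-5-(pivaloyloxy)-3-(tosyloxy)octa-2,7-dienoate | C=C[C@@H](C)[C@H](OC(=O)C(C)(C)C)C/C(OS(=O)(=O)c1ccc(C)cc1)=C(/C)C(=O)OC | intermediate
12 | ethynyltrimethylsilane | C#C[Si](C)(C)C | starting material
13 | methyl (2E,5R,6R)-2,6-dimethyl-5-(pivaloyloxy)-3-[(trimethylsilyl)ethynyl]octa-2,7-dienoate | C=C[C@@H](C)[C@H](OC(=O)C(C)(C)C)C/C(C#C[Si](C)(C)C)=C(/C)C(=O)OC | intermediate
14 | methyl (2E,5R,6R)-3-ethynyl-2,6-dimethyl-5-(pivaloyloxy)octa-2,7-dienoate | C=C[C@@H](C)[C@H](OC(=O)C(C)(C)C)C/C(C#C)=C(/C)C(=O)OC | intermediate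
15 | methyl (2E)-2-[(3aR,4R,5R)-4-methyl-2-oxo-5-(pivaloyloxy)-2,3,3a,4,5,6-hexahydro-7H-inden-7-ylidene]propanoate | O=C1C[C@@H]2[C@@H](C)[C@H](OC(=O)C(C)(C)C)C/C(=C(/C)C(=O)OC)C2=C1 | intermediate
16 | methyl (2E)-2-[(3aS,4R,5R,7aS)-2-[(dimethylphenylsilyl)oxy]-4-methyl-5-(pivaloyloxy)-3,3a,4,5,6,7a-hexahydro-7H-inden-7-ylidene]propanoate (cis-fused) | C[Si](C)(c3ccccc3)OC1C[C@@H]2[C@@H](C)[C@H](OC(=O)C(C)(C)C)C/C(=C(/C)C(=O)OC)[C@@H]2C=1 | intermediate
17 | dibromocarbene adduct of 16 (1-siloxy-6,6-dibromobicyclo[3.1.0]hexane unit, cyclopropane on either face) | C[Si](C)(c3ccccc3)OC14C[C@@H]2[C@@H](C)[C@H](OC(=O)C(C)(C)C)C/C(=C(/C)C(=O)OC)[C@@H]2C1C4(Br)Br | intermediate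
18 | methyl (2E)-2-[(3R,4R,4aS,8aS)-7-bromo-4-methyl-6-oxo-3-(pivaloyloxy)-3,4,4a,5,6,8a-hexahydronaphthalen-1(2H)-ylidene]propanoate | O=C1C[C@@H]2[C@@H](C)[C@H](OC(=O)C(C)(C)C)C/C(=C(/C)C(=O)OC)[C@@H]2C=C1Br | intermediate
19 | methyl (2E)-2-[(3R,4R,4aS,8aS)-4,7-dimethyl-6-oxo-3-(pivaloyloxy)-3,4,4a,5,6,8a-hexahydronaphthalen-1(2H)-ylidene]propanoate | O=C1C[C@@H]2[C@@H](C)[C@H](OC(=O)C(C)(C)C)C/C(=C(/C)C(=O)OC)[C@@H]2C=C1C | intermediate
20 | (2E)-2-[(3R,4R,4aS,6R,8aS)-3,6-dihydroxy-4,7-dimethyl-3,4,4a,5,6,8a-hexahydronaphthalen-1(2H)-ylidene]propan-1-ol | O[C@@H]1C[C@@H]2[C@@H](C)[C@H](O)C/C(=C(/C)CO)[C@@H]2C=C1C | intermediate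
21 | (2E)-2-[(3R,4R,4aS,6R,8aS)-3,6-dihydroxy-4,7-dimethyl-3,4,4a,5,6,8a-hexahydronaphthalen-1(2H)-ylidene]propyl formate | O[C@@H]1C[C@@H]2[C@@H](C)[C@H](O)C/C(=C(/C)COC=O)[C@@H]2C=C1C | intermediate
22 | (2E)-2-[(3R,4R,4aS,6R,8aS)-3,6-diacetoxy-4,7-dimethyl-3,4,4a,5,6,8a-hexahydronaphthalen-1(2H)-ylidene]propyl formate | CC(=O)O[C@@H]1C[C@@H]2[C@@H](C)[C@H](OC(C)=O)C/C(=C(/C)COC=O)[C@@H]2C=C1C | target

**Count and risks**

Total step count: 16. Longest linear sequence: 16 steps (from 1).

Steps most likely to fail: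

Step 10. The alkene may insert too slowly into the cobalt complex of the electron-poor, conjugated alkyne, so that alkyne oligomerisation or decomplexation outruns closure of the six-membered ring. The fallback sets out from 14 and returns at 15. The enyne is cyclised on zerovalent nickel, which favours electron-poor π-systems, with an isocyanide as the one-carbon unit (Ni(cod)2, PBu3, 2,6-dimethylphenyl isocyanide, THF). This gives the N-(2,6-dimethylphenyl)imine of 15, F1, which mild acid hydrolysis (aqueous oxalic acid, THF) converts into 15.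

Step 11. Hydride may be delivered to the wrong face of C8, because the C11 methyl of the twisted diene lies over the face of the C3 hydrogen, and this would give the trans ring fusion. The fallback replaces kinetic facial control by thermodynamic control; it sets out from 15 and returns at 19. The trans-fused silyl enol ether F2 is carried through step 12 (dibromocyclopropane F3, then trans-fused bromoenone F4) and step 13 to the trans-fused methyl enone F5. F5 is equilibrated with DBU in toluene at 60 °C through the extended dienolate formed by γ-deprotonation at C8. The cis isomer 19 should predominate, because in the trans isomer C9 is equatorial on ring B and eclipses the C11 methyl (allylic 1,3-strain).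

Step 12. tert-Butoxide may cleave the silyl enol ether or deprotonate the enoate at its γ-position faster than the carbene adds, or the adduct may fail to open cleanly. The fallback is an oxidative, base-free ring expansion; it sets out from 16 and returns at 19. Furukawa cyclopropanation (Et2Zn, CH2I2, CH2Cl2, 0 °C) gives the siloxycyclopropane F6. FeCl3 in DMF (Ito–Saegusa ring expansion by β-scission of the ring-fusion bond) gives the 3-chlorocyclohexanone F7. NaOAc in MeOH eliminates HCl to give the cyclohexenone F8, and I2 with pyridine in CH2Cl2 gives the 2-iodoenone F9. The Negishi methylation of step 13 then gives 19.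

**Further compounds**

F1 | step 10 | methyl (2E)-2-[(3aR,4R,5R)-2-[(2,6-dimethylphenyl)imino]-4-methyl-5-(pivaloyloxy)-2,3,3a,4,5,6-hexahydro-7H-inden-7-ylidene]propanoate | Cc3cccc(C)c3N=C1C[C@@H]2[C@@H](C)[C@H](OC(=O)C(C)(C)C)C/C(=C(/C)C(=O)OC)C2=C1
F2 | step 11 | trans-fused silyl enol ether, the (3aS,4R,5R,7aR) epimer of 16 | C[Si](C)(c3ccccc3)OC1C[C@@H]2[C@@H](C)[C@H](OC(=O)C(C)(C)C)C/C(=C(/C)C(=O)OC)[C@H]2C=1
F3 | step 11 | dibromocarbene adduct of F2 | C[Si](C)(c3ccccc3)OC14C[C@@H]2[C@@H](C)[C@H](OC(=O)C(C)(C)C)C/C(=C(/C)C(=O)OC)[C@H]2C1C4(Br)Br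
F4 | step 11 | trans-fused bromoenone, the (3R,4R,4aS,8aR) epimer of 18 | O=C1C[C@@H]2[C@@H](C)[C@H](OC(=O)C(C)(C)C)C/C(=C(/C)C(=O)OC)[C@H]2C=C1Br
F5 | step 11 | trans-fused methyl enone, the (3R,4R,4aS,8aR) epimer of 19 | O=C1C[C@@H]2[C@@H](C)[C@H](OC(=O)C(C)(C)C)C/C(=C(/C)C(=O)OC)[C@H]2C=C1C
F6 | step 12 | methylene adduct of 16 (1-siloxybicyclo[3.1.0]hexane unit) | C[Si](C)(c3ccccc3)OC14C[C@@H]2[C@@H](C)[C@H](OC(=O)C(C)(C)C)C/C(=C(/C)C(=O)OC)[C@@H]2C1C4
F7 | step 12 | methyl (2E)-2-[(3R,4R,4aR,8aR)-8-chloro-4-methyl-6-oxo-3-(pivaloyloxy)octahydronaphthalen-1(2H)-ylidene]propanoate | O=C1C[C@@H]2[C@@H](C)[C@H](OC(=O)C(C)(C)C)C/C(=C(/C)C(=O)OC)[C@@H]2C(Cl)C1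
F8 | step 12 | methyl (2E)-2-[(3R,4R,4aS,8aR)-4-methyl-6-oxo-3-(pivaloyloxy)-3,4,4a,5,6,8a-hexahydronaphthalen-1(2H)-ylidene]propanoate | O=C1C[C@@H]2[C@@H](C)[C@H](OC(=O)C(C)(C)C)C/C(=C(/C)C(=O)OC)[C@@H]2C=C1
F9 | step 12 | methyl (2E)-2-[(3R,4R,4aS,8aS)-7-iodo-4-methyl-6-oxo-3-(pivaloyloxy)-3,4,4a,5,6,8a-hexahydronaphthalen-1(2H)-ylidene]propanoate | O=C1C[C@@H]2[C@@H](C)[C@H](OC(=O)C(C)(C)C)C/C(=C(/C)C(=O)OC)[C@@H]2C=C1I
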